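**Plan**
- Retrosynthesis: the pyran ring F of the lower (epicatechin) unit is cut at two bonds, O1–C8a and C4–C4a, to a 3-alkoxyaryne on ring D and a three-carbon bromo alkoxide that carries ring E. Next the C4(u)–C6(l) aryl bond is cut through a 4-aryl-flav-3-ene back to a flavanone, then the C2–aryl bond of that flavanone.
- Enabling feature: ring D is a phloroglucinol nucleus with a local mirror through C6(l) and C8a(l). Before ring F exists, O5/O7 and C4a/C8 are pairwise equivalent, so a 4-chloro-2,6-dialkoxyphenyl group on C4(u) already encodes the 4→6 constitution. Chlorine marks C8a, and the C5 oxygen beside C4a tells the aryne which carbon takes oxygen.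
- Forward order: rings A/C/B (flavanone) → ring D added as an aryl cerium reagent → dehydration → hydroboration; the ring E fragment comes from a glycolate aldol; ring F is closed last; deprotection.
- Stereochemistry: C2(u) by catalytic asymmetric conjugate addition; C3(u) and C4(u) both relayed from C2(u) in one hydroboration; C2(l)/C3(l) from one Evans syn-aldol and carried into ring F untouched, which gives the 2,3-cis relation.

Key step: step 13

Assumption: the sense of induction in step 2 is assigned by analogy with β-substituted cyclic enones; the antipodal ligand is used should the flavanone prove to be 2R. Flavan numbering is used throughout; (u) is the upper unit (rings A, C, B), (l) the lower unit (rings D, F, E).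

**Step 1**
Reactants: 1 7-hydroxy-4H-chromen-4-one
Product: 2 7-(benzyloxy)-4H-chromen-4-one
Conditions: BnBr, K2CO3, DMF, rt
Reagents that add atoms: benzyl bromide, BrCc1ccccc1
Why: Williamson ether synthesis on the only phenol; the benzyl ether survives the organometallic steps and leaves by hydrogenolysis at the end.

**Step 2**
Reactants: 2 7-(benzyloxy)-4H-chromen-4-one; 3 [4-(benzyloxy)phenyl]boronic acid
Product: 4 (2S)-7-(benzyloxy)-2-[4-(benzyloxy)phenyl]chroman-4-one
Conditions: Pd(OCOCF3)2 (5 mol %), (R)-t-BuPyOx [(R)-4-tert-butyl-2-(pyridin-2-yl)-4,5-dihydrooxazole] (6 mol %), NH4PF6 (30 mol %), H2O (5 equiv), ClCH2CH2Cl, 60 °C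
Reagents that add atoms: none
Why: Asymmetric conjugate addition of an arylboronic acid to a chromone (Hayashi–Miyaura type with a pyridine–oxazoline ligand on divalent palladium); the aryl group adds to one face of C2=C3 and the palladium enolate is protonated, so C2 is set by the ligand.

**Step 3**
Reactants: 5 5-chlorobenzene-1,3-diol
Product: 6 5-chloro-2-iodobenzene-1,3-diol
Conditions: I2, NaHCO3, H2O, 0 °C to rt
Reagents that add atoms: iodine, II
Why: Electrophilic iodination of a resorcinol under hydrogencarbonate goes to the carbon between the two hydroxyl groups, here also para to chlorine, which fixes the future interflavan carbon without ambiguity.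

**Step 4**
Reactants: 6 5-chloro-2-iodobenzene-1,3-diol
Product: 7 5-chloro-2-iodo-1,3-bis(methoxymethoxy)benzene
Conditions: MOMCl, i-Pr2NEt, CH2Cl2, 0 °C to rt
Reagents that add atoms: chloromethyl methyl ether, COCCl
Why: Acetal protection of both phenols; the methoxymethyl groups later direct and chelate lithium beside chlorine and are removed in mild acid.

**Step 5**
Reactants: 7 5-chloro-2-iodo-1,3-bis(methoxymethoxy)benzene; 4 (2S)-7-(benzyloxy)-2-[4-(benzyloxy)phenyl]chroman-4-one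
Product: 10 (2S)-7-(benzyloxy)-2-[4-(benzyloxy)phenyl]-4-[4-chloro-2,6-bis(methoxymethoxy)phenyl]chroman-4-ol as a mixture of C4 epimers, via aryllithium 8 (not isolated), via aryl cerium dichloride 9 (not isolated)
Conditions: n-BuLi, THF, −78 °C; CeCl3, −78 °C; then 4, −78 to −20 °C; H2O
Reagents that add atoms: none
Why: Iodine–lithium exchange, transmetalation to cerium and 1,2-addition of the weakly basic organocerium reagent to the ketone (Imamoto conditions) avoid enolisation and retro-oxa-Michael opening of the flavanone, so C2 is kept; the carbinol configuration is lost in the next step.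

**Step 6**
Reactants: 10 (2S)-7-(benzyloxy)-2-[4-(benzyloxy)phenyl]-4-[4-chloro-2,6-bis(methoxymethoxy)phenyl]chroman-4-ol
Product: 11 (2S)-7-(benzyloxy)-2-[4-(benzyloxy)phenyl]-4-[4-chloro-2,6-bis(methoxymethoxy)phenyl]-2H-chromene
Conditions: MsCl, Et3N, DMAP (cat.), CH2Cl2, 0 °C to rt
Reagents that add atoms: none
Why: The tertiary, doubly benzylic mesylate ionises and loses H3 (E1 dehydration) under basic conditions, which spares the acetals and the allylic, benzylic C2–O1 bond.

**Step 7**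
Reactants: 11 (2S)-7-(benzyloxy)-2-[4-(benzyloxy)phenyl]-4-[4-chloro-2,6-bis(methoxymethoxy)phenyl]-2H-chromene
Product: 13 (2R,3S,4S)-7-(benzyloxy)-2-[4-(benzyloxy)phenyl]-4-[4-chloro-2,6-bis(methoxymethoxy)phenyl]chroman-3-ol, via alkylborane 12 (not isolated)
Conditions: BH3·THF, THF, 0 °C to rt; then NaOH, H2O2, 0 °C
Reagents that add atoms: hydrogen peroxide, OO
Why: Hydroboration–oxidation of a flav-3-ene puts boron on C3 and hydrogen on the diaryl-substituted C4 by syn addition to the face away from the C2 aryl group, so C3 (hydroxyl trans to ring B) and C4 (aryl trans to the hydroxyl, cis to ring B) are both relayed from C2 in one event; oxidation retains C3.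

**Step 8**
Reactants: 13 (2R,3S,4S)-7-(benzyloxy)-2-[4-(benzyloxy)phenyl]-4-[4-chloro-2,6-bis(methoxymethoxy)phenyl]chroman-3-ol
Product: 14 (2R,3S,4S)-3,7-bis(benzyloxy)-2-[4-(benzyloxy)phenyl]-4-[4-chloro-2,6-bis(methoxymethoxy)phenyl]chroman
Conditions: NaH, BnBr, Bu4NI (cat.), DMF, 0 °C to rt
Reagents that add atoms: benzyl bromide, BrCc1ccccc1
Why: Williamson ether synthesis removes the only acidic proton before the aryllithium chemistry; aryl chloride and acetals are inert.

**Step 9**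
Reactants: 15 (4S)-4-benzyloxazolidin-2-one; 16 2-(benzyloxy)acetyl chloride
Product: 17 (4S)-4-benzyl-3-[2-(benzyloxy)acetyl]oxazolidin-2-one
Conditions: n-BuLi, THF, −78 °C; then 16
Reagents that add atoms: none
Why: N-acylation of the lithiated oxazolidinone gives the glycolate imide; the stereocenter of the auxiliary is bought.

**Step 10**
Reactants: 17 (4S)-4-benzyl-3-[2-(benzyloxy)acetyl]oxazolidin-2-one; 18 3,4-bis(benzyloxy)benzaldehyde
Product: 20 (4S)-4-benzyl-3-[(2S,3R)-2-(benzyloxy)-3-[3,4-bis(benzyloxy)phenyl]-3-hydroxypropanoyl]oxazolidin-2-one, via boron enolate 19 (not isolated)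
Conditions: Bu2BOTf, Et3N, CH2Cl2, −78 to 0 °C; 18, −78 to 0 °C; then pH 7 buffer, MeOH, H2O2
Reagents that add atoms: none
Why: Evans syn-glycolate aldol: the Z boron enolate reacts through a chair (Zimmerman–Traxler) transition state on the face away from the benzyl group of the auxiliary, which sets both carbinol carbons (2S,3R, syn) in one event.

**Step 11**
Reactants: 20 (4S)-4-benzyl-3-[(2S,3R)-2-(benzyloxy)-3-[3,4-bis(benzyloxy)phenyl]-3-hydroxypropanoyl]oxazolidin-2-one
Product: 21 (1R,2R)-2-(benzyloxy)-1-[3,4-bis(benzyloxy)phenyl]propane-1,3-diol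
Conditions: LiBH4, THF, H2O (1 equiv), 0 °C
Reagents that add atoms: none
Why: Reductive cleavage of the imide to the primary alcohol releases the auxiliary and touches neither stereocenter (the descriptor at C2 changes only through priorities).

**Step 12**
Reactants: 21 (1R,2R)-2-(benzyloxy)-1-[3,4-bis(benzyloxy)phenyl]propane-1,3-diol
Product: 23 (1R,2S)-2-(benzyloxy)-1-[3,4-bis(benzyloxy)phenyl]-3-bromopropan-1-ol, via tosylate 22 (not isolated)
Conditions: TsCl (1.1 equiv), pyridine, CH2Cl2, 0 °C; then LiBr, acetone, 50 °C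
Reagents that add atoms: lithium bromide, [Li+].[Br-]
Why: The primary hydroxyl is sulfonylated in preference to the hindered benzylic one and bromide displaces the tosylate at CH2 (Finkelstein-type SN2); the free benzylic hydroxyl is the future O1.

**Step 13**
Reactants: 14 (2R,3S,4S)-3,7-bis(benzyloxy)-2-[4-(benzyloxy)phenyl]-4-[4-chloro-2,6-bis(methoxymethoxy)phenyl]chroman; 23 (1R,2S)-2-(benzyloxy)-1-[3,4-bis(benzyloxy)phenyl]-3-bromopropan-1-ol
Product: 28 (2R,3S,4S)-3,7-bis(benzyloxy)-2-[4-(benzyloxy)phenyl]-4-[(2R,3R)-3-(benzyloxy)-2-[3,4-bis(benzyloxy)phenyl]-5,7-bis(methoxymethoxy)chroman-6-yl]chroman, via aryllithium 24 (not isolated), via lithium alkoxide 25 (not isolated), via aryne 26 (not isolated), via aryllithium adduct 27 (not isolated)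
Conditions: 14, n-BuLi (1.05 equiv), THF, −78 °C, 1 h; add to 25 [from 23 (2 equiv), n-BuLi (2 equiv), THF, −78 °C]; −78 to −30 °C, then 0 °C to rt
Reagents that add atoms: none
Why: Proposed new method: on warming, the 2-lithio-1-chloroarene 24 loses LiCl to give aryne 26 (C4a≡C8a of ring D); the lithium alkoxide 25, held beside it in a mixed aggregate, adds its oxygen to C8a, and the aryl carbanion so formed at C4a (27) displaces the primary bromide in a 6-exo-tet closure of ring F, so the aryne takes up O1 and C4 in one operation. The closest known reaction types are the annulation of arynes with salicylates or 2-hydroxychalcones (oxygen adds, the aryl anion is trapped within the same molecule) and the Parham cycloalkylation of ortho-lithiated aryl 3-halopropyl ethers to chromans. The side of addition follows from the groups beside the triple bond: the C5 oxygen next to C4a makes C8a, which has only C8–H beside it, the electrophilic carbon (inductive and distortion control as in 3-alkoxybenzynes) and stabilises the charge at C4a by chelation. No stereocenter is formed; C2(l) and C3(l) come unchanged from 23 because no bond to either is made or broken, which secures the 2,3-cis relation that a closure through O1–C2 would put at risk. The step needs the 4→6 and not the 4→8 constitution, and this is secured because chlorine sits para to the interflavan carbon and the two positions beside it are equivalent by rotation about the C4(u)–C6(l) bond.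

**Step 14**
Reactants: 28 (2R,3S,4S)-3,7-bis(benzyloxy)-2-[4-(benzyloxy)phenyl]-4-[(2R,3R)-3-(benzyloxy)-2-[3,4-bis(benzyloxy)phenyl]-5,7-bis(methoxymethoxy)chroman-6-yl]chroman
Product: 29 (2R,3R)-3-(benzyloxy)-6-[(2R,3S,4S)-3,7-bis(benzyloxy)-2-[4-(benzyloxy)phenyl]chroman-4-yl]-2-[3,4-bis(benzyloxy)phenyl]chroman-5,7-diol
Conditions: HCl (from AcCl), MeOH–THF, 0 °C to rt
Reagents that add atoms: none
Why: Acid-catalysed acetal exchange frees the two ring D phenols; the interflavan bond of a 5-deoxy upper unit resists acid, and benzyl ethers are untouched.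

**Step 15**
Reactants: 29 (2R,3R)-3-(benzyloxy)-6-[(2R,3S,4S)-3,7-bis(benzyloxy)-2-[4-(benzyloxy)phenyl]chroman-4-yl]-2-[3,4-bis(benzyloxy)phenyl]chroman-5,7-diol
Product: 30 (2R,3S,4S)-4-[(2R,3R)-2-(3,4-dihydroxyphenyl)-3,5,7-trihydroxychroman-6-yl]-2-(4-hydroxyphenyl)chroman-3,7-diol
Conditions: H2 (1 atm), Pd(OH)2/C, THF–MeOH, rt
Reagents that add atoms: none
Why: Hydrogenolysis of the six benzyl ethers under the conditions standard for benzylated proanthocyanidins should leave the ring C–O bonds and all five stereocenters intact.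

**Compound list**
1 | 7-hydroxy-4H-chromen-4-one | O=c1ccoc2cc(O)ccc12 | starting material
2 | 7-(benzyloxy)-4H-chromen-4-one | O=c1ccoc2cc(OCc3ccccc3)ccc12 | intermediate
3 | [4-(benzyloxy)phenyl]boronic acid | OB(O)c1ccc(OCc2ccccc2)cc1 | starting material
4 | (2S)-7-(benzyloxy)-2-[4-(benzyloxy)phenyl]chroman-4-one | O=C1C[C@@H](c2ccc(OCc3ccccc3)cc2)Oc2cc(OCc3ccccc3)ccc12 | intermediate
5 | 5-chlorobenzene-1,3-diol | Oc1cc(O)cc(Cl)c1 | starting material
6 | 5-chloro-2-iodobenzene-1,3-diol | Oc1cc(Cl)cc(O)c1I | intermediate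
7 | 5-chloro-2-iodo-1,3-bis(methoxymethoxy)benzene | COCOc1cc(Cl)cc(OCOC)c1I | intermediate
8 | [4-chloro-2,6-bis(methoxymethoxy)phenyl]lithium | [Li]c1c(OCOC)cc(Cl)cc1OCOC | intermediate
9 | dichloro[4-chloro-2,6-bis(methoxymethoxy)phenyl]cerium | Cl[Ce](Cl)c1c(OCOC)cc(Cl)cc1OCOC | intermediate
10 | (2S)-7-(benzyloxy)-2-[4-(benzyloxy)phenyl]-4-[4-chloro-2,6-bis(methoxymethoxy)phenyl]chroman-4-ol (C4 epimers) | OC1(c2c(OCOC)cc(Cl)cc2OCOC)C[C@@H](c2ccc(OCc3ccccc3)cc2)Oc2cc(OCc3ccccc3)ccc12 | intermediate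
11 | (2S)-7-(benzyloxy)-2-[4-(benzyloxy)phenyl]-4-[4-chloro-2,6-bis(methoxymethoxy)phenyl]-2H-chromene | COCOc1cc(Cl)cc(OCOC)c1C1=C[C@@H](c2ccc(OCc3ccccc3)cc2)Oc2cc(OCc3ccccc3)ccc12 | intermediate
12 | [(2S,3S,4S)-7-(benzyloxy)-2-[4-(benzyloxy)phenyl]-4-[4-chloro-2,6-bis(methoxymethoxy)phenyl]chroman-3-yl]borane | c1ccccc1COc1ccc([C@H]2Oc3cc(OCc4ccccc4)ccc3[C@@H](c3c(OCOC)cc(Cl)cc3OCOC)[C@@H]2B)cc1 | intermediate
13 | (2R,3S,4S)-7-(benzyloxy)-2-[4-(benzyloxy)phenyl]-4-[4-chloro-2,6-bis(methoxymethoxy)phenyl]chroman-3-ol | c1ccccc1COc1ccc([C@H]2Oc3cc(OCc4ccccc4)ccc3[C@@H](c3c(OCOC)cc(Cl)cc3OCOC)[C@@H]2O)cc1 | intermediate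
14 | (2R,3S,4S)-3,7-bis(benzyloxy)-2-[4-(benzyloxy)phenyl]-4-[4-chloro-2,6-bis(methoxymethoxy)phenyl]chroman | c1ccccc1COc1ccc([C@H]2Oc3cc(OCc4ccccc4)ccc3[C@@H](c3c(OCOC)cc(Cl)cc3OCOC)[C@@H]2OCc2ccccc2)cc1 | intermediate
15 | (4S)-4-benzyloxazolidin-2-one | O=C1N[C@@H](Cc2ccccc2)CO1 | starting material
16 | 2-(benzyloxy)acetyl chloride | ClC(=O)COCc1ccccc1 | starting material
17 | (4S)-4-benzyl-3-[2-(benzyloxy)acetyl]oxazolidin-2-one | O=C1OC[C@H](Cc2ccccc2)N1C(=O)COCc1ccccc1 | intermediate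
18 | 3,4-bis(benzyloxy)benzaldehyde | O=Cc1ccc(OCc2ccccc2)c(OCc2ccccc2)c1 | starting material
19 | Z dibutylboron enolate of 17 | CCCCB(CCCC)O/C(=C\OCc1ccccc1)N1C(=O)OC[C@@H]1Cc1ccccc1 | intermediate
20 | (4S)-4-benzyl-3-[(2S,3R)-2-(benzyloxy)-3-[3,4-bis(benzyloxy)phenyl]-3-hydroxypropanoyl]oxazolidin-2-one | O=C(N1C(=O)OC[C@@H]1Cc1ccccc1)[C@@H](OCc1ccccc1)[C@H](O)c1ccc(OCc2ccccc2)c(OCc2ccccc2)c1 | intermediate
21 | (1R,2R)-2-(benzyloxy)-1-[3,4-bis(benzyloxy)phenyl]propane-1,3-diol | OC[C@@H](OCc1ccccc1)[C@@H](c1ccc(OCc2ccccc2)c(OCc2ccccc2)c1)O | intermediate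
22 | (2R,3R)-2-(benzyloxy)-3-[3,4-bis(benzyloxy)phenyl]-3-hydroxypropyl 4-methylbenzenesulfonate | Cc1ccc(cc1)S(=O)(=O)OC[C@@H](OCc1ccccc1)[C@@H](c1ccc(OCc2ccccc2)c(OCc2ccccc2)c1)O | intermediate
23 | (1R,2S)-2-(benzyloxy)-1-[3,4-bis(benzyloxy)phenyl]-3-bromopropan-1-ol | BrC[C@@H](OCc1ccccc1)[C@@H](c1ccc(OCc2ccccc2)c(OCc2ccccc2)c1)O | intermediate
24 | 14 lithiated on ring D between chlorine and one methoxymethoxy group | c1ccccc1COc1ccc([C@H]2Oc3cc(OCc4ccccc4)ccc3[C@@H](c3c(OCOC)c([Li])c(Cl)cc3OCOC)[C@@H]2OCc2ccccc2)cc1 | intermediate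
25 | lithium alkoxide of 23 | BrC[C@@H](OCc1ccccc1)[C@@H](c1ccc(OCc2ccccc2)c(OCc2ccccc2)c1)O[Li] | intermediate
26 | ring D aryne (C4a≡C8a) derived from 24 | c1ccccc1COc1ccc([C@H]2Oc3cc(OCc4ccccc4)ccc3[C@@H](C3=C(OCOC)C#CC=C3OCOC)[C@@H]2OCc2ccccc2)cc1 | intermediate
27 | aryl ether with lithium at C4a and the bromomethyl group still open | c1ccccc1COc1ccc([C@H]2Oc3cc(OCc4ccccc4)ccc3[C@@H](c3c(OCOC)c([Li])c(O[C@H](c4ccc(OCc5ccccc5)c(OCc5ccccc5)c4)[C@H](OCc4ccccc4)CBr)cc3OCOC)[C@@H]2OCc2ccccc2)cc1 | intermediate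
28 | (2R,3S,4S)-3,7-bis(benzyloxy)-2-[4-(benzyloxy)phenyl]-4-[(2R,3R)-3-(benzyloxy)-2-[3,4-bis(benzyloxy)phenyl]-5,7-bis(methoxymethoxy)chroman-6-yl]chroman | c1ccccc1COc1ccc([C@H]2Oc3cc(OCc4ccccc4)ccc3[C@@H](c3c(OCOC)cc4c(c3OCOC)C[C@@H](OCc3ccccc3)[C@@H](c3ccc(OCc5ccccc5)c(OCc5ccccc5)c3)O4)[C@@H]2OCc2ccccc2)cc1 | intermediate
29 | (2R,3R)-3-(benzyloxy)-6-[(2R,3S,4S)-3,7-bis(benzyloxy)-2-[4-(benzyloxy)phenyl]chroman-4-yl]-2-[3,4-bis(benzyloxy)phenyl]chroman-5,7-diol | c1ccccc1COc1ccc([C@H]2Oc3cc(OCc4ccccc4)ccc3[C@@H](c3c(O)cc4c(c3O)C[C@@H](OCc3ccccc3)[C@@H](c3ccc(OCc5ccccc5)c(OCc5ccccc5)c3)O4)[C@@H]2OCc2ccccc2)cc1 | intermediate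
30 | (2R,3S,4S)-4-[(2R,3R)-2-(3,4-dihydroxyphenyl)-3,5,7-trihydroxychroman-6-yl]-2-(4-hydroxyphenyl)chroman-3,7-diol | Oc1ccc([C@H]2Oc3cc(O)ccc3[C@@H](c3c(O)cc4c(c3O)C[C@@H](O)[C@@H](c3ccc(O)c(O)c3)O4)[C@@H]2O)cc1 | target

**Totals**
Total steps: 15. Longest linear sequence: 9 steps (1, 2, 5, 6, 7, 8, 13, 14, 15).

**Steps most likely to fail**

1. Step 13 (Proposed new method). Capture of the aryne by the lithium alkoxide may be slower than attack by a second aryllithium, or the bromo alkoxide may close to an oxetane or fragment before the aryne forms. Fallback, from 20 and 14, back at 28, all known chemistry: 20 is silylated (TBSOTf, 2,6-lutidine) to the silyl ether F1, reduced with LiBH4 to the primary alcohol F2 and converted with Tf2O and 2,6-di-tert-butylpyridine into the triflate F3. Aryllithium 24, made from 14 as above and kept at −78 °C so that LiCl is not lost, is alkylated by F3 to the chloroarene F4. Bu4NF frees the benzylic alcohol F5, and palladium-catalysed intramolecular aryl ether formation (Pd(OAc)2, 2-(di-tert-butylphosphino)-1,1'-binaphthyl, Cs2CO3, toluene, 80 °C) closes ring F with retention to give 28.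

2. Step 5. The crowded aryl metal may enolise the flavanone (ring opening and loss of C2 configuration) or fail to add. Fallback, from 4 and 7, back at 11 (step 6 is skipped): ketone 4 is turned into the enol triflate F6 (KHMDS, PhNTf2, THF, −78 °C); aryllithium 8 from 7 is quenched with 2-isopropoxy-4,4,5,5-tetramethyl-1,3,2-dioxaborolane to the boronate F7; Suzuki–Miyaura coupling of F6 with F7 (Pd(PPh3)4, K3PO4, DMF, 80 °C; the aryl chloride is inert to this catalyst) gives 11.

3. Step 2. Facial control may be incomplete on the electron-rich chromone, or the boronic acid may protodeboronate. Fallback, from 2 and 3, back at 4: the same addition with an achiral ligand (Pd(OCOCF3)2, 2,2'-bipyridine) gives the racemic flavanone F8. Kinetic resolution by transfer hydrogenation (RuCl(p-cymene)[(R,R)-TsDPEN], HCO2H–Et3N) should reduce the 2R ketone to the cis-flavan-4-ol F9 and leave 4, which is separated by chromatography.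

**Further compounds**
F1 | step 13 | (4S)-4-benzyl-3-[(2S,3R)-2-(benzyloxy)-3-[3,4-bis(benzyloxy)phenyl]-3-[(tert-butyldimethylsilyl)oxy]propanoyl]oxazolidin-2-one | O=C(N1C(=O)OC[C@@H]1Cc1ccccc1)[C@@H](OCc1ccccc1)[C@H](O[Si](C)(C)C(C)(C)C)c1ccc(OCc2ccccc2)c(OCc2ccccc2)c1
F2 | step 13 | (2R,3R)-2-(benzyloxy)-3-[3,4-bis(benzyloxy)phenyl]-3-[(tert-butyldimethylsilyl)oxy]propan-1-ol | OC[C@@H](OCc1ccccc1)[C@@H](c1ccc(OCc2ccccc2)c(OCc2ccccc2)c1)O[Si](C)(C)C(C)(C)C
F3 | step 13 | (2R,3R)-2-(benzyloxy)-3-[3,4-bis(benzyloxy)phenyl]-3-[(tert-butyldimethylsilyl)oxy]propyl trifluoromethanesulfonate | FC(F)(F)S(=O)(=O)OC[C@@H](OCc1ccccc1)[C@@H](c1ccc(OCc2ccccc2)c(OCc2ccccc2)c1)O[Si](C)(C)C(C)(C)C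
F4 | step 13 | 14 carrying the (2R,3R)-2-(benzyloxy)-3-[3,4-bis(benzyloxy)phenyl]-3-[(tert-butyldimethylsilyl)oxy]propyl group on ring D between chlorine and a methoxymethoxy group | c1ccccc1COc1ccc([C@H]2Oc3cc(OCc4ccccc4)ccc3[C@@H](c3c(OCOC)cc(Cl)c(C[C@@H](OCc4ccccc4)[C@@H](c4ccc(OCc5ccccc5)c(OCc5ccccc5)c4)O[Si](C)(C)C(C)(C)C)c3OCOC)[C@@H]2OCc2ccccc2)cc1
F5 | step 13 | benzylic alcohol from F4 | c1ccccc1COc1ccc([C@H]2Oc3cc(OCc4ccccc4)ccc3[C@@H](c3c(OCOC)cc(Cl)c(C[C@@H](OCc4ccccc4)[C@@H](c4ccc(OCc5ccccc5)c(OCc5ccccc5)c4)O)c3OCOC)[C@@H]2OCc2ccccc2)cc1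
F6 | step 5 | (2S)-7-(benzyloxy)-2-[4-(benzyloxy)phenyl]-2H-chromen-4-yl trifluoromethanesulfonate | FC(F)(F)S(=O)(=O)OC1=C[C@@H](c2ccc(OCc3ccccc3)cc2)Oc2cc(OCc3ccccc3)ccc12
F7 | step 5 | 2-[4-chloro-2,6-bis(methoxymethoxy)phenyl]-4,4,5,5-tetramethyl-1,3,2-dioxaborolane | COCOc1cc(Cl)cc(OCOC)c1B1OC(C)(C)C(C)(C)O1
F8 | step 2 | racemic 7-(benzyloxy)-2-[4-(benzyloxy)phenyl]chroman-4-one | O=C1CC(c2ccc(OCc3ccccc3)cc2)Oc2cc(OCc3ccccc3)ccc12
F9 | step 2 | (2R,4R)-7-(benzyloxy)-2-[4-(benzyloxy)phenyl]chroman-4-ol | O[C@@H]1C[C@H](c2ccc(OCc3ccccc3)cc2)Oc2cc(OCc3ccccc3)ccc21
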